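Ring B holds one unsubstituted methylene, C4 (tetralin numbering), wedged between C4a of the electron-rich ring A and C3. Removing it contracts ring B to a trans-2,3-disubstituted indan-1-one that already carries C1 with ring C and C2 with its methoxymethyl arm, the carbonyl carbon being the future C3. In the forward direction the carbon of trimethylsilyldiazomethane is slipped into the aryl–carbonyl bond: C4a migrates, the C3–C4 and C4–C4a bonds form, and the five-membered ring grows into ring B in a single operation, leaving a C3 ketone for the last arm. C1 is set by an asymmetric reductive Heck cyclisation; C2 and C3 follow from substrate and thermodynamic control.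

Key step: step 6

Remark: the locants C1–C4 and C4a and the ring letters A–C follow the tetralin numbering of the target in all intermediates.
Assumption: the (S)-antipode of the bisphosphine is taken to give (R)-5. Both antipodes are commercial, so the other one is used if the sense of induction proves opposite.

Step 1
Reactants: 1 3,4-dimethoxyacetophenone
Product: 2 1-(2-bromo-4,5-dimethoxyphenyl)ethan-1-one
Conditions: NBS (1.05 equiv), MeCN, 0 °C → rt, dark
Reagents that add atoms: N-bromosuccinimide, O=C1CCC(=O)N1Br
Why: Electrophilic aromatic bromination: in polar acetonitrile without acid or radical initiator NBS brominates the ring and not the acetyl methyl group, and it attacks C6, which is para to the 3-methoxy group and the only unhindered activated position.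

Step 2
Reactants: 2 1-(2-bromo-4,5-dimethoxyphenyl)ethan-1-one; 3 veratraldehyde
Product: 4 (E)-1-(2-bromo-4,5-dimethoxyphenyl)-3-(3,4-dimethoxyphenyl)prop-2-en-1-one
Conditions: KOH, EtOH–H2O, rt
Reagents that add atoms: none
Why: Claisen–Schmidt condensation: only 2 can enolise and only 3 is an aldehyde, and E1cB dehydration of the aldol should give the conjugated E-enone as the thermodynamic product.

Step 3
Reactants: 4 (E)-2'-bromochalcone
Product: 5 (3R)-3-(3,4-dimethoxyphenyl)-5,6-dimethoxyindan-1-one
Conditions: Pd(OAc)2 (5 mol %), (S)-3,5-Xyl-MeO-BIPHEP (6 mol %), iPr2NEt (3 equiv), PhCO2H (1 equiv), ethylene glycol, 90 °C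
Reagents that add atoms: none
Why: Asymmetric intramolecular reductive Heck reaction: the C–Br bond adds oxidatively to zerovalent palladium, the hydrogen-bond donors (ammonium benzoate, glycol) pull bromide off the metal, the cationic aryl–palladium bisphosphine complex inserts into the enone face-selectively to join the ring A carbon to the β-carbon, and the palladium enolate, which has no syn β-hydrogen, is released reductively at the expense of the amine, so that the chiral ligand sets C1 as R.

Step 4
Reactants: 5 (3R)-3-arylindanone
Product: 7 (1R)-[1-(3,4-dimethoxyphenyl)-5,6-dimethoxy-1H-inden-3-yl]oxy(trimethyl)silane, via lithium enolate 6 (not isolated)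
Conditions: LiN(SiMe3)2 (1.0 equiv), THF, −78 °C; Me3SiCl, −78 → 0 °C; non-aqueous work-up
Reagents that add atoms: chlorotrimethylsilane, C[Si](C)(C)Cl
Why: Kinetic enolisation and O-silylation: C2 carries the only α-hydrogens, and the amine-free low-temperature protocol avoids the base-mediated 1,3-prototropic shift of 1-aryl-1H-indenes that could erase the C1 stereocentre.

Step 5
Reactants: 7 silyl enol ether
Product: 8 (2R,3R)-3-(3,4-dimethoxyphenyl)-5,6-dimethoxy-2-(methoxymethyl)indan-1-one (trans)
Conditions: MeOCH2Cl (1.2 equiv), ZnBr2 (5 mol %), CH2Cl2, −20 → 0 °C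
Reagents that add atoms: chloromethyl methyl ether, COCCl
Why: Lewis-acid-induced α-alkylation of a silyl enol ether with an SN1-active α-chloro ether (Mukaiyama type): the enol ether outcompetes ring C for the methoxymethyl cation and captures it at C2 on the indene face opposite the C1 aryl group, which sets C2 trans (also the equilibrium arrangement of this epimerisable centre) and installs the finished methyl ether without passing through a retro-aldol-prone β-hydroxy ketone.

Step 6
Reactants: 8 trans-2-(methoxymethyl)-3-arylindanone; 9 trimethylsilyldiazomethane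
Product: 11 (3R,4R)-4-(3,4-dimethoxyphenyl)-6,7-dimethoxy-3-(methoxymethyl)-3,4-dihydronaphthalen-2(1H)-one (trans; carbonyl at C3 of the target), via C4-silyl ketone 10 (not isolated)
Conditions: 9 (2 M in hexanes, 1.5 equiv), BF3·OEt2 (1.5 equiv), CH2Cl2, −78 → −20 °C; then 1 M aq HCl, THF, 0 °C
Reagents that add atoms: trimethylsilyldiazomethane (9), C[Si](C)(C)C=[N+]=[N-]
Why: BF3 binds the carbonyl oxygen of 8, the nucleophilic diazo carbon of 9 adds to the carbonyl carbon (future C3), and in the resulting β-diazonio alkoxide the C3–C4a bond swings onto the diazo carbon antiperiplanar to the departing N2, giving 10, whose benzylic C–Si bond is cleaved by the acidic work-up. The closest known reaction type is the Tiffeneau–Demjanov-like (Büchner–Curtius–Schlotterbeck) homologation of aryl ketones, 1-indanones and 1-tetralones with diazomethane or its silyl analogue under Lewis acid promotion. Ring B is not closed by a cyclisation but arises by a one-atom ring expansion (five to six) through a 1,2-aryl shift that creates C3–C4 and C4–C4a. No lasting stereocentre is created, since the silyl-bearing C4 ends as CH2; C1 is remote from the events, and C2, α to the carbonyl before and after, keeps its trans relation to the C1 aryl group because that is its equilibrium position. The step needs migration of C4a instead of C2, which is secured by the methoxy group para to C4a (a phenonium-like transition state is stabilised) and by the clash of the Me3Si group with the branched C2, which disfavours the rotamer that would move C2. The bulky silyl group in 10 also shields the new, more electrophilic ketone from a second insertion, while monodentate BF3 and low temperature keep the β-methoxy group from being eliminated.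

Step 7
Reactants: 11 trans-2-tetralone
Product: 13 (3R,4R)-4-(3,4-dimethoxyphenyl)-6,7-dimethoxy-3-(methoxymethyl)-3,4-dihydronaphthalen-2-yl trifluoromethanesulfonate (C3=C4 enol triflate), via lithium enolate 12 (not isolated)
Conditions: LiN(SiMe3)2 (1.1 equiv), THF, −78 °C (11 added to the base); PhNTf2, −78 → 0 °C
Reagents that add atoms: N-phenylbis(trifluoromethanesulfonimide), O=S(=O)(N(c1ccccc1)S(=O)(=O)C(F)(F)F)C(F)(F)F
Why: Regioselective enolate formation and O-triflation: the benzylic C4 hydrogens are far more acidic and less hindered than C2–H, so the ring-A-conjugated C3=C4 enolate forms, C2 is not touched and β-elimination of methoxide is avoided.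

Step 8
Reactants: 13 enol triflate
Product: 14 methyl (3S,4R)-4-(3,4-dimethoxyphenyl)-6,7-dimethoxy-3-(methoxymethyl)-3,4-dihydronaphthalene-2-carboxylate
Conditions: Pd(PPh3)4 (5 mol %), CO (1 atm), MeOH, Et3N, DMF, 60 °C
Reagents that add atoms: carbon monoxide, [C-]#[O+]; methanol, CO
Why: Palladium-catalysed alkoxycarbonylation of an enol triflate: oxidative addition to zerovalent palladium, CO insertion and methanolysis of the acylpalladium species attach the last skeletal carbon to C3.

Step 9
Reactants: 14 unsaturated ester
Product: 16 methyl (2S,3S,4R)-4-(3,4-dimethoxyphenyl)-6,7-dimethoxy-3-(methoxymethyl)-1,2,3,4-tetrahydronaphthalene-2-carboxylate (all-trans), via C3-epimeric esters 15 (not isolated)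
Conditions: H2 (1 atm), Pd/C, EtOAc–MeOH, rt; filter; NaOMe (0.5 equiv), MeOH, reflux
Reagents that add atoms: none
Why: Heterogeneous hydrogenation of the cinnamate-type C3=C4 bond followed by methoxide-mediated epimerisation through the ester enolate: C3 is the only acidic centre, so equilibration should collect the material in the isomer whose aryl, methoxymethyl and ester groups are all (pseudo)equatorial, that is with C3 trans to C2.

Step 10
Reactants: 16 all-trans ester
Product: 17 [(2S,3S,4R)-4-(3,4-dimethoxyphenyl)-6,7-dimethoxy-3-(methoxymethyl)-1,2,3,4-tetrahydronaphthalen-2-yl]methanol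
Conditions: LiAlH4, THF, 0 °C
Reagents that add atoms: none
Why: Standard hydride reduction of an ester to the primary alcohol; the ethers and the three stereocentres are inert to LiAlH4.

Step 11
Reactants: 17 primary alcohol
Product: 19 phyltetralin (1R,2S,3S)-1-(3,4-dimethoxyphenyl)-6,7-dimethoxy-2,3-bis(methoxymethyl)-1,2,3,4-tetrahydronaphthalene, via sodium alkoxide 18 (not isolated)
Conditions: NaH, MeI, THF, 0 °C → rt
Reagents that add atoms: iodomethane, CI
Why: Williamson ether synthesis on an unhindered primary alkoxide; no acidic C–H and no base-labile group remain.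

Compound list
1 | 3,4-dimethoxyacetophenone | CC(=O)c1ccc(OC)c(OC)c1 | starting material
2 | 1-(2-bromo-4,5-dimethoxyphenyl)ethan-1-one | CC(=O)c1cc(OC)c(OC)cc1Br | intermediate
3 | veratraldehyde (3,4-dimethoxybenzaldehyde) | O=Cc1ccc(OC)c(OC)c1 | starting material
4 | (E)-1-(2-bromo-4,5-dimethoxyphenyl)-3-(3,4-dimethoxyphenyl)prop-2-en-1-one | COc1ccc(/C=C/C(=O)c2cc(OC)c(OC)cc2Br)cc1OC | intermediate
5 | (3R)-3-(3,4-dimethoxyphenyl)-5,6-dimethoxyindan-1-one | O=C1c2cc(OC)c(OC)cc2[C@@H](c2ccc(OC)c(OC)c2)C1 | intermediate
6 | lithium enolate of 5 | [Li+].[O-]C=1c2cc(OC)c(OC)cc2[C@@H](c2ccc(OC)c(OC)c2)C=1 | intermediate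
7 | (1R)-[1-(3,4-dimethoxyphenyl)-5,6-dimethoxy-1H-inden-3-yl]oxy(trimethyl)silane | C[Si](C)(C)OC=1c2cc(OC)c(OC)cc2[C@@H](c2ccc(OC)c(OC)c2)C=1 | intermediate
8 | (2R,3R)-3-(3,4-dimethoxyphenyl)-5,6-dimethoxy-2-(methoxymethyl)indan-1-one | O=C1c2cc(OC)c(OC)cc2[C@@H](c2ccc(OC)c(OC)c2)[C@@H]1COC | intermediate
9 | trimethylsilyldiazomethane | C[Si](C)(C)C=[N+]=[N-] | starting material
10 | (3R,4R)-4-(3,4-dimethoxyphenyl)-6,7-dimethoxy-3-(methoxymethyl)-1-(trimethylsilyl)-3,4-dihydronaphthalen-2(1H)-one, silyl-bearing carbon undefined | O=C1C([Si](C)(C)C)c2cc(OC)c(OC)cc2[C@@H](c2ccc(OC)c(OC)c2)[C@@H]1COC | intermediate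
11 | (3R,4R)-4-(3,4-dimethoxyphenyl)-6,7-dimethoxy-3-(methoxymethyl)-3,4-dihydronaphthalen-2(1H)-one | O=C1Cc2cc(OC)c(OC)cc2[C@@H](c2ccc(OC)c(OC)c2)[C@@H]1COC | intermediate
12 | lithium C3=C4 enolate of 11 | [Li+].[O-]C1=Cc2cc(OC)c(OC)cc2[C@@H](c2ccc(OC)c(OC)c2)[C@@H]1COC | intermediate
13 | (3R,4R)-4-(3,4-dimethoxyphenyl)-6,7-dimethoxy-3-(methoxymethyl)-3,4-dihydronaphthalen-2-yl trifluoromethanesulfonate | O=S(=O)(OC1=Cc2cc(OC)c(OC)cc2[C@@H](c2ccc(OC)c(OC)c2)[C@@H]1COC)C(F)(F)F | intermediate
14 | methyl (3S,4R)-4-(3,4-dimethoxyphenyl)-6,7-dimethoxy-3-(methoxymethyl)-3,4-dihydronaphthalene-2-carboxylate | COC(=O)C1=Cc2cc(OC)c(OC)cc2[C@@H](c2ccc(OC)c(OC)c2)[C@@H]1COC | intermediate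
15 | methyl (3S,4R)-4-(3,4-dimethoxyphenyl)-6,7-dimethoxy-3-(methoxymethyl)-1,2,3,4-tetrahydronaphthalene-2-carboxylate, epimers at the ester-bearing carbon | COC(=O)C1Cc2cc(OC)c(OC)cc2[C@@H](c2ccc(OC)c(OC)c2)[C@@H]1COC | intermediate
16 | methyl (2S,3S,4R)-4-(3,4-dimethoxyphenyl)-6,7-dimethoxy-3-(methoxymethyl)-1,2,3,4-tetrahydronaphthalene-2-carboxylate | COC(=O)[C@H]1Cc2cc(OC)c(OC)cc2[C@@H](c2ccc(OC)c(OC)c2)[C@@H]1COC | intermediate
17 | [(2S,3S,4R)-4-(3,4-dimethoxyphenyl)-6,7-dimethoxy-3-(methoxymethyl)-1,2,3,4-tetrahydronaphthalen-2-yl]methanol | OC[C@H]1Cc2cc(OC)c(OC)cc2[C@@H](c2ccc(OC)c(OC)c2)[C@@H]1COC | intermediate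
18 | sodium alkoxide of 17 | [Na+].[O-]C[C@H]1Cc2cc(OC)c(OC)cc2[C@@H](c2ccc(OC)c(OC)c2)[C@@H]1COC | intermediate
19 | phyltetralin, (1R,2S,3S)-1-(3,4-dimethoxyphenyl)-6,7-dimethoxy-2,3-bis(methoxymethyl)-1,2,3,4-tetrahydronaphthalene | COC[C@H]1Cc2cc(OC)c(OC)cc2[C@@H](c2ccc(OC)c(OC)c2)[C@@H]1COC | target

Total step count: 11. Longest linear sequence: 11 steps (from 1).

Steps most likely to fail

(a) Step 6.
- **What may go wrong:** The carbonyl group of 8 is deactivated by the para-methoxy group, so addition of the diazo carbon may be slow. Migration of C2 or collapse of the adduct to an epoxide may compete, and the Lewis acid may provoke loss of methanol.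
- **Fallback:** This reaches the same aryl shift from an alkene instead of a diazonium ion. Setting out from 8, a Petasis methylenation (Cp2TiMe2, toluene, 75 °C; non-basic, so no β-elimination) would give (1R,2S)-1-(3,4-dimethoxyphenyl)-5,6-dimethoxy-2-(methoxymethyl)-3-methylidene-2,3-dihydro-1H-indene F1. Treatment with PhI(OH)OTs in 95 % MeOH at rt would place the trivalent iodine on the terminal CH2 and methanol on the benzylic carbon. Departure of PhI then drives the 1,2-shift of C4a. Hydrolysis of the resulting oxocarbenium ion returns to the route at 11.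

(b) Step 3.
- **What may go wrong:** Bromide may remain on palladium, so that insertion runs through a neutral and poorly face-selective complex. Premature hydrodebromination, or β-hydride elimination towards the indenone, may also consume material.
- **Fallback:** This replaces the aryl–palladium insertion by an aryl–rhodium conjugate addition. Setting out from 4, a Miyaura borylation (B2pin2, PdCl2(dppf), KOAc, dioxane, 80 °C) would give (E)-1-[4,5-dimethoxy-2-(4,4,5,5-tetramethyl-1,3,2-dioxaborolan-2-yl)phenyl]-3-(3,4-dimethoxyphenyl)prop-2-en-1-one F2. A rhodium-catalysed asymmetric intramolecular 1,4-addition follows, using [Rh(C2H4)2Cl]2, the MonoPhos antipode that leads to R, aq K3PO4 and toluene. Protonolysis of the rhodium enolate returns to the route at 5.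

(c) Step 9.
- **What may go wrong:** The equilibrium at C3 may not lie far enough on the trans side, which would leave an epimer mixture to be separated and recycled.
- **Fallback:** This brings in the whole arm by cross-coupling and sets C3 kinetically. Setting out from 13, a Stille coupling with Bu3SnCH2OMe (Pd(PPh3)4, LiCl, dioxane, reflux) would give (1R,2S)-1-(3,4-dimethoxyphenyl)-6,7-dimethoxy-2,3-bis(methoxymethyl)-1,2-dihydronaphthalene F3. Ether-directed hydrogenation with [Ir(cod)(PCy3)(py)]PF6 (H2, CH2Cl2, rt) should then act. The oxygen of the C2 arm is the only donor held on one face of the C3=C4 bond, so it should bind the cationic iridium and deliver hydrogen from that face. This pushes the C3 arm trans and returns to the route directly at 19. The main route is preferred because it keeps an epimerisable centre as a means of correction.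

Further compounds
F1 | step 6 | (1R,2S)-1-(3,4-dimethoxyphenyl)-5,6-dimethoxy-2-(methoxymethyl)-3-methylidene-2,3-dihydro-1H-indene | C=C1c2cc(OC)c(OC)cc2[C@@H](c2ccc(OC)c(OC)c2)[C@@H]1COC
F2 | step 3 | (E)-1-[4,5-dimethoxy-2-(4,4,5,5-tetramethyl-1,3,2-dioxaborolan-2-yl)phenyl]-3-(3,4-dimethoxyphenyl)prop-2-en-1-one | COc1ccc(/C=C/C(=O)c2cc(OC)c(OC)cc2B2OC(C)(C)C(C)(C)O2)cc1OC
F3 | step 9 | (1R,2S)-1-(3,4-dimethoxyphenyl)-6,7-dimethoxy-2,3-bis(methoxymethyl)-1,2-dihydronaphthalene | COCC1=Cc2cc(OC)c(OC)cc2[C@@H](c2ccc(OC)c(OC)c2)[C@@H]1COC
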